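**Retrosynthetic overview**
1. Target 19 ⇒ alkynyl chromone 16 + (S)-β-butyrolactone 17. The dihydropyranone is made last by a two-carbon ring expansion of the β-lactone (the alkyne is inserted into the acyl C–O bond); its stereocenter comes from 17.
2. 16 ⇒ 15 (chelation-controlled 5-O-demethylation) ⇒ o-hydroxyacetophenone 13 (Claisen condensation and cyclodehydration close the chromone pyranone ring).
3. 13 ⇒ symmetric phenol 11 (Fries acylation; the symmetry of 11 forces the side chain to C6 of the chromone).
4. 11 ⇒ ester 7 (C–H borylation/oxidation brings in the third ring oxygen; ester-to-alkyne homologation) ⇒ aryl bromide 4 + bromoester 5 (Negishi coupling; side-chain stereocenter from the chiral pool) ⇒ resorcinol 1.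
5. Ring order: benzene ring (bought) → chromone pyranone ring (step 7) → dihydropyranone ring (step 9).

Assumption: methyl (2S)-3-bromo-2-methylpropanoate 5 and (S)-β-butyrolactone 17 are bought as single enantiomers; all other atom sources are common reagents.

**Route**

Step 1
Reactants: 1 resorcinol (benzene-1,3-diol)
Product: 2 1,3-dimethoxybenzene
Conditions: Me2SO4 (2.4 equiv), K2CO3 (3 equiv), acetone, reflux
Reagents that add atoms: dimethyl sulfate, COS(=O)(=O)OC
Why: Double Williamson O-methylation of the two phenols under carbonate base is essentially quantitative and creates no stereocenter.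

Step 2
Reactants: 2 1,3-dimethoxybenzene
Product: 4 2-bromo-1,3-dimethoxybenzene, via aryllithium 3 (not isolated)
Conditions: n-BuLi (1.1 equiv), THF, 0 °C to rt; BrCH2CH2Br (1.2 equiv), −78 °C to rt
Reagents that add atoms: n-butyllithium, [Li]CCCC (lithium of 3 only); 1,2-dibromoethane, BrCCBr
Why: Directed ortho-metalation puts lithium on C2 between the two cooperating methoxy groups, and bromine transfer from 1,2-dibromoethane traps the aryllithium without electrophilic over-bromination of the ring.

Step 3
Reactants: 4 2-bromo-1,3-dimethoxybenzene; 5 methyl (2S)-3-bromo-2-methylpropanoate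
Product: 7 methyl (2R)-3-(2,6-dimethoxyphenyl)-2-methylpropanoate, via organozinc bromide 6 (not isolated)
Conditions: 5, Zn dust (1.5 equiv), LiCl (1.5 equiv), THF, 40 °C; then 4, Pd(OAc)2 (2 mol%), SPhos (4 mol%), THF, 60 °C
Reagents that add atoms: zinc, [Zn] (zinc of 6 only)
Why: Negishi coupling: zinc inserts into the primary C–Br bond of 5 without touching the neighbouring stereocenter, and Pd/SPhos couples such alkylzinc halides with di-ortho-substituted aryl bromides faster than β-hydride elimination; the stereocenter is the chiral-pool center of 5, whose descriptor changes from S to R only because the CIP rank of the CH2 arm changes.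

Step 4
Reactants: 7 methyl (2R)-3-(2,6-dimethoxyphenyl)-2-methylpropanoate
Product: 9 methyl (2R)-3-(4-hydroxy-2,6-dimethoxyphenyl)-2-methylpropanoate, via aryl pinacolboronate 8 (not isolated)
Conditions: B2pin2 (1.0 equiv), [Ir(OMe)(cod)]2 (1.5 mol%), dtbpy (3 mol%), THF, 80 °C; then 2KHSO5·KHSO4·K2SO4, acetone/H2O, rt
Reagents that add atoms: bis(pinacolato)diboron, CC1(C)OB(OC1(C)C)B1OC(C)(C)C(C)(C)O1 (boron ester of 8 only); potassium peroxymonosulfate, [K+].[O-]S(=O)(=O)OO
Why: Sterically controlled iridium-catalysed C–H borylation selects the only ring C–H with no ortho substituent (para to the side chain), and one-pot ipso-oxidation of the boronate by peroxymonosulfate gives the phenol under near-neutral conditions that leave the ester and its α-stereocenter untouched.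

Step 5
Reactants: 9 methyl (2R)-3-(4-hydroxy-2,6-dimethoxyphenyl)-2-methylpropanoate
Product: 11 3,5-dimethoxy-4-[(2R)-2-methylbut-3-yn-1-yl]phenol, via aldehyde 10 (not isolated)
Conditions: i-Bu2AlH (2.1 equiv), CH2Cl2, −78 °C; then MeOH, K2CO3 (4 equiv), dimethyl (1-diazo-2-oxopropyl)phosphonate (1.5 equiv), −78 °C to rt
Reagents that add atoms: dimethyl (1-diazo-2-oxopropyl)phosphonate, CC(=O)C(=[N+]=[N-])P(=O)(OC)OC
Why: One-pot partial reduction and Seyferth–Gilbert homologation (Ohira–Bestmann variant): the aluminium hemiacetal formed at −78 °C releases aldehyde 10 into methanolic K2CO3, where the diazophosphonate converts it to the terminal alkyne under conditions that α-methyl aldehydes of this kind normally survive without appreciable epimerization.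

Step 6
Reactants: 11 3,5-dimethoxy-4-[(2R)-2-methylbut-3-yn-1-yl]phenol
Product: 13 1-{6-hydroxy-2,4-dimethoxy-3-[(2R)-2-methylbut-3-yn-1-yl]phenyl}ethan-1-one, via aryl acetate 12 (not isolated)
Conditions: Ac2O (1.2 equiv), Sc(OTf)3 (10 mol%), toluene/MeNO2, rt then 80 °C
Reagents that add atoms: acetic anhydride, CC(=O)OC(C)=O
Why: O-acetylation followed by scandium-triflate-catalysed Fries rearrangement moves the acetyl group to the ortho carbon; the two free ring positions of 11 are equivalent, so a single hydrogen-bonded ortho-hydroxyacetophenone forms and the remote stereocenter is not involved.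

Step 7
Reactants: 13 1-{6-hydroxy-2,4-dimethoxy-3-[(2R)-2-methylbut-3-yn-1-yl]phenyl}ethan-1-one
Product: 15 5,7-dimethoxy-2-methyl-6-[(2R)-2-methylbut-3-yn-1-yl]-4H-chromen-4-one, via diketone 14 (not isolated)
Conditions: LiN(SiMe3)2 (3.2 equiv), THF, −78 °C; EtOAc (1.5 equiv), −78 °C to rt; then conc. HCl, MeOH, 50 °C
Reagents that add atoms: ethyl acetate, CCOC(C)=O
Why: Claisen condensation of the lithium enolate of 13 with ethyl acetate gives β-diketone 14, and acid-catalysed cyclodehydration through the only free phenol closes the 2-methylchromone, so the alkyl chain necessarily ends up at C6 between the two methoxy groups.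

Step 8
Reactants: 15 5,7-dimethoxy-2-methyl-6-[(2R)-2-methylbut-3-yn-1-yl]-4H-chromen-4-one
Product: 16 5-hydroxy-7-methoxy-2-methyl-6-[(2R)-2-methylbut-3-yn-1-yl]-4H-chromen-4-one
Conditions: BCl3 (1.5 equiv), CH2Cl2, −78 to −20 °C; then H2O
Reagents that add atoms: none
Why: Chelation-controlled Lewis-acid ether cleavage: BCl3 bound to the C4 carbonyl cleaves only the peri 5-methoxy group, the 7-methoxy group has no chelating partner, and the alkyne is inert at this temperature.

Step 9
Reactants: 16 5-hydroxy-7-methoxy-2-methyl-6-[(2R)-2-methylbut-3-yn-1-yl]-4H-chromen-4-one; 17 (4S)-4-methyloxetan-2-one ((S)-β-butyrolactone)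
Product: 19 5-hydroxy-7-methoxy-2-methyl-6-{(2R)-2-[(2S)-2-methyl-4-oxo-3,4-dihydro-2H-pyran-6-yl]propyl}-4H-chromen-4-one (CNP0231471.1), via hydroxy ynone 18 (not isolated)
Conditions: chloro[1,3-bis(2,6-diisopropylphenyl)imidazol-2-ylidene]copper (10 mol%), Cs2CO3 (20 mol%), 17 (1.5 equiv, added over 4 h), THF, 40 °C
Reagents that add atoms: none
Why: Proposed new method: copper-catalysed insertion of a terminal alkyne into the acyl C–O bond of a β-lactone, a non-pericyclic two-carbon ring expansion (oxetan-2-one to 2,3-dihydro-4H-pyran-4-one); the carbonate-ligated NHC–copper complex metalates the alkyne C–H of 16 (as in copper-catalysed alkyne carboxylation), the electron-rich copper acetylide adds to the strained lactone carbonyl of 17 as it is known to add to CO2, the tetrahedral intermediate collapses with acyl C–O cleavage (relief of four-ring strain) to the copper alkoxide of hydroxy ynone 18, and this alkoxide closes by 6-endo-dig oxa-Michael addition (oxycupration, then protonolysis by the next alkyne or the phenol) to give 19 and return the acetylide; the terminal alkyne carbon becomes C5 and the substituted carbon becomes C6, the O–C2 bond of the lactone is never broken so the (S) center of 17 is carried over unchanged, the side-chain center is not touched, and copper stays monovalent throughout; the closest known reaction types are copper-catalysed acylation of terminal alkynes with acid chlorides to ynones, NHC–copper carboxylation of terminal alkynes, and base- or coinage-metal-catalysed 6-endo cyclization of β-hydroxy ynones to dihydropyranones.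

**Compound list**
1 | resorcinol (benzene-1,3-diol) | Oc1cccc(O)c1 | starting material
2 | 1,3-dimethoxybenzene | COc1cccc(OC)c1 | intermediate
3 | (2,6-dimethoxyphenyl)lithium | [Li]c1c(OC)cccc1OC | intermediate
4 | 2-bromo-1,3-dimethoxybenzene | COc1cccc(OC)c1Br | intermediate
5 | methyl (2S)-3-bromo-2-methylpropanoate | COC(=O)[C@H](C)CBr | starting material
6 | bromo[(2S)-3-methoxy-2-methyl-3-oxopropyl]zinc | COC(=O)[C@H](C)C[Zn]Br | intermediate
7 | methyl (2R)-3-(2,6-dimethoxyphenyl)-2-methylpropanoate | COC(=O)[C@H](C)Cc1c(OC)cccc1OC | intermediate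
8 | methyl (2R)-3-[2,6-dimethoxy-4-(4,4,5,5-tetramethyl-1,3,2-dioxaborolan-2-yl)phenyl]-2-methylpropanoate | COC(=O)[C@H](C)Cc1c(OC)cc(cc1OC)B1OC(C)(C)C(C)(C)O1 | intermediate
9 | methyl (2R)-3-(4-hydroxy-2,6-dimethoxyphenyl)-2-methylpropanoate | COC(=O)[C@H](C)Cc1c(OC)cc(O)cc1OC | intermediate
10 | (2R)-3-(4-hydroxy-2,6-dimethoxyphenyl)-2-methylpropanal | O=C[C@H](C)Cc1c(OC)cc(O)cc1OC | intermediate
11 | 3,5-dimethoxy-4-[(2R)-2-methylbut-3-yn-1-yl]phenol | C#C[C@H](C)Cc1c(OC)cc(O)cc1OC | intermediate
12 | 3,5-dimethoxy-4-[(2R)-2-methylbut-3-yn-1-yl]phenyl acetate | CC(=O)Oc1cc(OC)c(C[C@@H](C)C#C)c(OC)c1 | intermediate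
13 | 1-{6-hydroxy-2,4-dimethoxy-3-[(2R)-2-methylbut-3-yn-1-yl]phenyl}ethan-1-one | CC(=O)c1c(O)cc(OC)c(C[C@@H](C)C#C)c1OC | intermediate
14 | 1-{6-hydroxy-2,4-dimethoxy-3-[(2R)-2-methylbut-3-yn-1-yl]phenyl}butane-1,3-dione | CC(=O)CC(=O)c1c(O)cc(OC)c(C[C@@H](C)C#C)c1OC | intermediate
15 | 5,7-dimethoxy-2-methyl-6-[(2R)-2-methylbut-3-yn-1-yl]-4H-chromen-4-one | COc1cc2oc(C)cc(=O)c2c(OC)c1C[C@@H](C)C#C | intermediate
16 | 5-hydroxy-7-methoxy-2-methyl-6-[(2R)-2-methylbut-3-yn-1-yl]-4H-chromen-4-one | COc1cc2oc(C)cc(=O)c2c(O)c1C[C@@H](C)C#C | intermediate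
17 | (4S)-4-methyloxetan-2-one ((S)-β-butyrolactone) | C[C@H]1CC(=O)O1 | starting material
18 | 5-hydroxy-6-[(2R,7S)-7-hydroxy-2-methyl-5-oxooct-3-yn-1-yl]-7-methoxy-2-methyl-4H-chromen-4-one | COc1cc2oc(C)cc(=O)c2c(O)c1C[C@@H](C)C#CC(=O)C[C@H](C)O | intermediate
19 | 5-hydroxy-7-methoxy-2-methyl-6-{(2R)-2-[(2S)-2-methyl-4-oxo-3,4-dihydro-2H-pyran-6-yl]propyl}-4H-chromen-4-one | COc1cc2oc(C)cc(=O)c2c(O)c1C[C@@H](C)C1=CC(=O)C[C@H](C)O1 | target

**Step count and risks**
Total step count: 9. Longest linear sequence: 9 (resorcinol 1 to target 19; 5 and 17 enter as bought).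

Three steps most likely to fail:

Step 9 (the proposed ring expansion). The copper acetylide may be too weak a nucleophile for the lactone carbonyl, so that 17 oligomerizes or eliminates to crotonate instead. The chelating 5-hydroxy-4-oxo unit of 16 may sequester the copper. Ynone 18 may isomerize through its γ-hydrogen before it cyclizes, which would erode the side-chain center. The fallback uses known chemistry, sets out from 16 and comes back at 18, which is then closed to 19. Methyl (3S)-3-hydroxybutanoate F1 (bought) is silylated with TBSCl/imidazole to methyl (3S)-3-[(tert-butyldimethylsilyl)oxy]butanoate F2. Saponification with LiOH gives (3S)-3-[(tert-butyldimethylsilyl)oxy]butanoic acid F3, and (COCl)2 with catalytic DMF gives (3S)-3-[(tert-butyldimethylsilyl)oxy]butanoyl chloride F4. Acyl Sonogashira coupling of F4 with 16 (PdCl2(PPh3)2 2 mol%, CuI 4 mol%, Et3N, THF, rt) gives 6-[(2R,7S)-7-[(tert-butyldimethylsilyl)oxy]-2-methyl-5-oxooct-3-yn-1-yl]-5-hydroxy-7-methoxy-2-methyl-4H-chromen-4-one F5. HF·pyridine (THF, 0 °C) frees 18, and Ph3PAuCl/AgOTf (5 mol%, CH2Cl2, rt) effects the established 6-endo-dig cyclization of the β-hydroxy ynone to 19.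

Step 5 (one-pot ester to alkyne). The free phenol and the aluminium salts can cause over-reduction to the alcohol, and aldehyde 10 may partly epimerize in methanolic carbonate. The fallback sets out from 9 and comes back at 11 by a stepwise, non-diazo homologation. i-Bu2AlH at −78 °C with tartrate work-up gives isolated 10. CBr4/PPh3/Et3N (CH2Cl2, 0 °C) converts it to 4-[(2R)-4,4-dibromo-2-methylbut-3-en-1-yl]-3,5-dimethoxyphenol F6 without enolizing conditions. n-BuLi (3.3 equiv, THF, −78 °C) then gives 11 by the Corey–Fuchs sequence (Fritsch–Buttenberg–Wiechell 1,2-shift).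

Step 6 (Fries acylation next to a terminal alkyne). The Lewis-acidic triflate at 80 °C may hydrate or oligomerize the alkyne, or stall through chelation by the product. The fallback sets out from 11 and comes back at 13 by a neutral photochemical route. Ac2O/pyridine gives isolated aryl acetate 12. Photo-Fries rearrangement (254 nm, degassed MeOH, rt) moves the acetyl group through a radical pair to the only open (ortho) position, the para position being blocked. No compound outside the list is made (F0).

Further compounds
F1 | step 9 | methyl (3S)-3-hydroxybutanoate | COC(=O)C[C@H](C)O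
F2 | step 9 | methyl (3S)-3-[(tert-butyldimethylsilyl)oxy]butanoate | COC(=O)C[C@H](C)O[Si](C)(C)C(C)(C)C
F3 | step 9 | (3S)-3-[(tert-butyldimethylsilyl)oxy]butanoic acid | OC(=O)C[C@H](C)O[Si](C)(C)C(C)(C)C
F4 | step 9 | (3S)-3-[(tert-butyldimethylsilyl)oxy]butanoyl chloride | ClC(=O)C[C@H](C)O[Si](C)(C)C(C)(C)C
F5 | step 9 | 6-[(2R,7S)-7-[(tert-butyldimethylsilyl)oxy]-2-methyl-5-oxooct-3-yn-1-yl]-5-hydroxy-7-methoxy-2-methyl-4H-chromen-4-one | COc1cc2oc(C)cc(=O)c2c(O)c1C[C@@H](C)C#CC(=O)C[C@H](C)O[Si](C)(C)C(C)(C)C
F6 | step 5 | 4-[(2R)-4,4-dibromo-2-methylbut-3-en-1-yl]-3,5-dimethoxyphenol | BrC(Br)=C[C@H](C)Cc1c(OC)cc(O)cc1OC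
F0 | step 6 | none | none
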